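**Strategy.** The cyclohexane ring carries a trans C1–O(ester)/C6–C7 pair across from the C3(Me)–C4 oxirane. Read as a masked C3=C4 olefin, that oxirane reveals a 4-methylcyclohexene, the retron of an isoprene Diels–Alder reaction. One catalytic enantioselective [4+2] between isoprene and an (E)-3-acyloxyacryloyl oxazolidinone forms C1–C2 and C5–C6, closes the carbocycle and fixes C1 and C6 together. The dienophile is built with the 3-methylbutanoate of the target already on the enol oxygen, so the ester never has to be exchanged. Afterwards the imide carbon C7 becomes the spiro-oxirane (Sharpless epoxidation), C2 is oxidised through the C3=C4 olefin, and C9–C12 arrive by Nozaki–Hiyama–Kishi coupling.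

Key step: step 3

Numbering used throughout: ring C1 (CH–O-ester), C2, C3 (C–CH3), C4, C5, C6; side chain C7 (on C6), C8 (oxirane CH2), C9, C10=C11, C12 (CMe2OH). β is the ring face of the C6 side chain, α the face of the C1 oxygen.

Assumption: the β-acyloxy imide is taken to bind the copper catalyst in the same two-point, s-cis fashion as simple acryloyl and crotonoyl imides, so the known sense of induction is carried over.

**Route**

Step 1
Reactants: 1 oxazolidin-2-one; 2 propiolic acid
Product: 3 N-propioloyl oxazolidinone
Conditions: DCC, DMAP (cat.), CH2Cl2, 0 °C to rt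
Reagents that add atoms: none
Why: Carbodiimide (Steglich-type) N-acylation, in which DMAP passes the activated propioloyl group on to the weakly nucleophilic carbamate nitrogen at low temperature; no stereocentre is involved.

Step 2
Reactants: 3 N-propioloyl oxazolidinone; 4 isovaleric acid (3-methylbutanoic acid)
Product: 5 (E)-3-(3-methylbutanoyloxy)acryloyl oxazolidinone
Conditions: DABCO (10 mol %), CH2Cl2, 0 °C to rt
Reagents that add atoms: none
Why: Tertiary-amine-catalysed conjugate addition of a carboxylic acid to an acceptor-substituted terminal alkyne, in which DABCO adds first and the carboxylate replaces it by addition–elimination, so the thermodynamically preferred (E)-enol ester should result.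

Step 3
Reactants: 5 (E)-3-(3-methylbutanoyloxy)acryloyl oxazolidinone; 6 isoprene
Product: 7 trans cycloadduct (C1 isovalerate, C6 acyl oxazolidinone, C3=C4 olefin)
Conditions: [Cu((S,S)-t-Bu-box)](SbF6)2 (10 mol %), isoprene (5 equiv), CH2Cl2, 0 °C to rt; t-Bu-box = 2,2'-(propane-2,2-diyl)bis(4-tert-butyl-4,5-dihydrooxazole)
Reagents that add atoms: none
Why: Both imide carbonyls chelate the cationic divalent copper centre, which holds the dienophile s-cis and lowers its LUMO, and isoprene then adds in a concerted suprafacial [4+2] cycloaddition. The closest known reaction type is the copper–bis(oxazoline)-catalysed Diels–Alder reaction of β-substituted acryloyl oxazolidinones with simple dienes. The cyclohexene ring is closed by an intermolecular cycloaddition in which both sigma bonds (C1–C2 and C5–C6) form in one step. C6 is controlled by the ligand, whose tert-butyl group covers the Si face of the α-carbon so that the diene bonds to the Re face, and C1 is controlled by the (E)-geometry of the enol ester, which is carried over as the trans C1–O/C6–acyl relationship. The step needs regioselectivity (methyl 1,4 to the acyl-bearing carbon), which the substrate secures because the chelated imide puts the larger LUMO coefficient on its β-carbon and the methyl group puts the larger HOMO coefficient on the adjacent CH2 terminus of isoprene; endo/exo selectivity is not needed because the diene termini carry no substituents.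

Step 4
Reactants: 7 trans cycloadduct
Product: 8 S-ethyl thioester
Conditions: EtSH, n-BuLi, THF, 0 °C
Reagents that add atoms: ethanethiol, CCS (used as lithium ethanethiolate)
Why: Thiolate transacylation of an N-acyl oxazolidinone, in which the soft, weakly basic thiolate attacks only the activated exocyclic imide carbonyl, so the alkyl ester, the β-acyloxy relationship and both stereocentres should stay untouched.

Step 5
Reactants: 8 S-ethyl thioester
Product: 9 methyl ketone
Conditions: Me2CuLi (from MeLi and CuI), Et2O, −78 °C
Reagents that add atoms: lithium dimethylcuprate, [Li+].C[Cu-]C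
Why: Ketone synthesis from a thioester with a Gilman cuprate, which is acylated at low temperature, does not add to the ketone formed and leaves the ordinary ester alone.

Step 6
Reactants: 9 methyl ketone
Product: 10 enol triflate
Conditions: PhNTf2, then KN(SiMe3)2 added slowly, THF, −78 °C
Reagents that add atoms: N-phenylbis(trifluoromethanesulfonimide), O=S(=O)(N(c1ccccc1)S(=O)(=O)C(F)(F)F)C(F)(F)F
Why: Kinetic enol triflate formation, in which the hindered amide base removes a methyl proton with the triflyl donor already present, so the terminal enolate should be O-sulfonylated before it can attack the neighbouring ester or equilibrate to the C6 enolate; C6 is not touched.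

Step 7
Reactants: 10 enol triflate
Product: 11 C2 allylic alcohol (hydroxyl expected cis to the C1 ester)
Conditions: SeO2 (0.3 equiv), t-BuOOH, CH2Cl2, rt
Reagents that add atoms: tert-butyl hydroperoxide, CC(C)(C)OO; selenium dioxide, O=[Se]=O (catalytic oxygen carrier)
Why: Riley-type allylic oxidation, in which an ene reaction puts selenium on C4 and takes hydrogen from the ring CH2 on the more substituted olefin terminus (C2), and a [2,3]-sigmatropic shift returns the olefin to C3=C4 with oxygen on C2 (axial delivery, a configuration erased in step 8), while the electron-poor enol triflate should not react.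

Step 8
Reactants: 11 C2 allylic alcohol
Product: 12 enone
Conditions: DMP, CH2Cl2, 0 °C to rt
Reagents that add atoms: none
Why: Dess–Martin oxidation of a secondary allylic alcohol to the conjugated enone, which also converges any enone already formed in step 7 and removes the C2 stereocentre.

Step 9
Reactants: 12 enone
Product: 13 trans allylic alcohol (C2–OH β)
Conditions: NaBH4, CeCl3·7H2O, MeOH, −78 °C
Reagents that add atoms: none
Why: Luche 1,2-reduction, in which hydride adds axially to the cerium-activated carbonyl, anti to the axial C1–H, so the new C2 hydroxyl should be equatorial, trans to the C1 ester and cis to the C6 substituent; the enol triflate and the ester are inert.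

Step 10
Reactants: 13 trans allylic alcohol
Product: 14 bis-allylic diol
Conditions: Bu3SnCH2OH, Pd(PPh3)4 (5 mol %), LiCl, 1,4-dioxane, 90 °C
Reagents that add atoms: (tributylstannyl)methanol, CCCC[Sn](CCCC)(CCCC)CO
Why: Stille coupling of an enol triflate, in which the C7–O bond adds oxidatively to zerovalent palladium, the hydroxymethyl group is transferred selectively from tin and reductive elimination gives the 2-substituted allylic alcohol without touching a stereocentre.

Step 11
Reactants: 14 bis-allylic diol
Product: 15 oxirane diol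
Conditions: Ti(OiPr)4 (10 mol %), L-(+)-diisopropyl tartrate (12 mol %), t-BuOOH, 4 Å MS, CH2Cl2, −20 °C
Reagents that add atoms: tert-butyl hydroperoxide, CC(C)(C)OO
Why: Sharpless asymmetric epoxidation, in which the titanium–L-(+)-tartrate complex binds the primary allylic alcohol and delivers oxygen to the C7=C8 face that gives the (S)-oxiranylmethanol (reagent control sets C7), while the cyclic secondary allylic alcohol is a poor substrate for this catalyst.

Step 12
Reactants: 15 oxirane diol
Product: 16 bis-oxirane diol
Conditions: VO(acac)2 (5 mol %), t-BuOOH, CH2Cl2, 0 °C to rt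
Reagents that add atoms: tert-butyl hydroperoxide, CC(C)(C)OO
Why: Vanadium-catalysed hydroxyl-directed epoxidation, in which the C2 vanadate ester delivers the peroxide oxygen to the adjacent C3=C4 bond on its own β face, setting C3 and C4 syn to the C2 hydroxyl, that is cis to the C6 side chain and trans to the C1 ester.

Step 13
Reactants: 16 bis-oxirane diol
Product: 17 oxirane aldehyde
Conditions: TEMPO (10 mol %), PhI(OAc)2, CH2Cl2, rt
Reagents that add atoms: none
Why: Oxoammonium (TEMPO) oxidation with PhI(OAc)2 as terminal oxidant, selective for the primary over the secondary alcohol; quaternary C7 cannot epimerise, and the β-oxirane on the same face should disfavour the ring conformation needed for lactol formation with the C2 hydroxyl.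

Step 14
Reactants: 18 2-methylbut-3-yn-2-ol
Product: 20 (E)-vinyl iodide, via vinylstannane 19 (not isolated)
Conditions: Bu3SnH, PdCl2(PPh3)2 (2 mol %), THF, 0 °C to rt; then I2, 0 °C
Reagents that add atoms: iodine, [I][I]; tributyltin hydride, CCCC[SnH](CCCC)CCCC (its tin group stays only in 19)
Why: Palladium-catalysed syn-hydrostannation puts tin on the terminal carbon, away from the bulky carbinol, to give the (E)-vinylstannane, and iododestannylation proceeds with retention of the olefin geometry.

Step 15
Reactants: 17 oxirane aldehyde; 20 (E)-vinyl iodide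
Product: 21 triol (both C9 epimers)
Conditions: CrCl2 (4 equiv), NiCl2 (2 mol %), DMSO, rt
Reagents that add atoms: none
Why: Nozaki–Hiyama–Kishi coupling, in which nickel-catalysed activation of the vinyl iodide and transmetalation give an alkenyl species of trivalent chromium that adds only to the aldehyde and tolerates the free hydroxyls, the ester and both oxiranes; the C9 carbinol forms as an epimer mixture that step 16 removes.

Step 16
Reactants: 21 triol
Product: 22 target CNP0292003.1
Conditions: DMP (3 equiv), NaHCO3, CH2Cl2, 0 °C to rt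
Reagents that add atoms: none
Why: Dess–Martin oxidation of both secondary alcohols (C2 and C9) to the ring ketone and the (E)-enone under buffered, non-epimerising conditions; the tertiary C12 hydroxyl cannot be oxidised.

**Compound list**

1 | 1,3-oxazolidin-2-one | O=C1NCCO1 | starting material
2 | propiolic acid (prop-2-ynoic acid) | C#CC(O)=O | starting material
3 | 3-(prop-2-ynoyl)-1,3-oxazolidin-2-one | C#CC(=O)N1CCOC1=O | intermediate
4 | 3-methylbutanoic acid (isovaleric acid) | CC(C)CC(O)=O | starting material
5 | 3-[(2E)-3-(3-methylbutanoyloxy)prop-2-enoyl]-1,3-oxazolidin-2-one | CC(C)CC(=O)O/C=C/C(=O)N1CCOC1=O | intermediate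
6 | isoprene (2-methylbuta-1,3-diene) | C=CC(C)=C | starting material
7 | (1R,6R)-3-methyl-6-(2-oxo-1,3-oxazolidine-3-carbonyl)cyclohex-3-en-1-yl 3-methylbutanoate | CC(C)CC(=O)O[C@@H]1CC(C)=CC[C@H]1C(=O)N1CCOC1=O | intermediate
8 | (1R,6R)-6-[(ethylsulfanyl)carbonyl]-3-methylcyclohex-3-en-1-yl 3-methylbutanoate | CC(C)CC(=O)O[C@@H]1CC(C)=CC[C@H]1C(=O)SCC | intermediate
9 | (1R,6R)-6-acetyl-3-methylcyclohex-3-en-1-yl 3-methylbutanoate | CC(C)CC(=O)O[C@@H]1CC(C)=CC[C@H]1C(C)=O | intermediate
10 | (1R,6R)-3-methyl-6-{1-[(trifluoromethanesulfonyl)oxy]ethenyl}cyclohex-3-en-1-yl 3-methylbutanoate | CC(C)CC(=O)O[C@@H]1CC(C)=CC[C@H]1C(=C)OS(=O)(=O)C(F)(F)F | intermediate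
11 | (1S,2R,6R)-2-hydroxy-3-methyl-6-{1-[(trifluoromethanesulfonyl)oxy]ethenyl}cyclohex-3-en-1-yl 3-methylbutanoate (C2–OH cis to the ester; expected major epimer) | CC(C)CC(=O)O[C@@H]1[C@H](O)C(C)=CC[C@H]1C(=C)OS(=O)(=O)C(F)(F)F | intermediate
12 | (1S,6R)-3-methyl-2-oxo-6-{1-[(trifluoromethanesulfonyl)oxy]ethenyl}cyclohex-3-en-1-yl 3-methylbutanoate | CC(C)CC(=O)O[C@@H]1C(=O)C(C)=CC[C@H]1C(=C)OS(=O)(=O)C(F)(F)F | intermediate
13 | (1S,2S,6R)-2-hydroxy-3-methyl-6-{1-[(trifluoromethanesulfonyl)oxy]ethenyl}cyclohex-3-en-1-yl 3-methylbutanoate (C2–OH trans to the ester) | CC(C)CC(=O)O[C@@H]1[C@@H](O)C(C)=CC[C@H]1C(=C)OS(=O)(=O)C(F)(F)F | intermediate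
14 | (1S,2S,6S)-2-hydroxy-6-(3-hydroxyprop-1-en-2-yl)-3-methylcyclohex-3-en-1-yl 3-methylbutanoate | CC(C)CC(=O)O[C@@H]1[C@@H](O)C(C)=CC[C@H]1C(=C)CO | intermediate
15 | (1S,2S,6R)-2-hydroxy-6-[(2S)-2-(hydroxymethyl)oxiran-2-yl]-3-methylcyclohex-3-en-1-yl 3-methylbutanoate | CC(C)CC(=O)O[C@@H]1[C@@H](O)C(C)=CC[C@H]1[C@]1(CO)CO1 | intermediate
16 | (1R,2R,3S,4R,6S)-2-hydroxy-4-[(2S)-2-(hydroxymethyl)oxiran-2-yl]-1-methyl-7-oxabicyclo[4.1.0]heptan-3-yl 3-methylbutanoate | CC(C)CC(=O)O[C@@H]1[C@@H](O)[C@@]2(C)O[C@H]2C[C@H]1[C@]1(CO)CO1 | intermediate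
17 | (1R,2R,3S,4R,6S)-4-[(2R)-2-formyloxiran-2-yl]-2-hydroxy-1-methyl-7-oxabicyclo[4.1.0]heptan-3-yl 3-methylbutanoate | CC(C)CC(=O)O[C@@H]1[C@@H](O)[C@@]2(C)O[C@H]2C[C@H]1[C@]1(C=O)CO1 | intermediate
18 | 2-methylbut-3-yn-2-ol | CC(C)(O)C#C | starting material
19 | (3E)-2-methyl-4-(tributylstannyl)but-3-en-2-ol | CCCC[Sn](CCCC)(CCCC)/C=C/C(C)(C)O | intermediate
20 | (3E)-4-iodo-2-methylbut-3-en-2-ol | CC(C)(O)/C=C/I | intermediate
21 | (1R,2R,3S,4R,6S)-4-{(2R)-2-[(2E)-1,4-dihydroxy-4-methylpent-2-en-1-yl]oxiran-2-yl}-2-hydroxy-1-methyl-7-oxabicyclo[4.1.0]heptan-3-yl 3-methylbutanoate (both C9 epimers) | CC(C)CC(=O)O[C@@H]1[C@@H](O)[C@@]2(C)O[C@H]2C[C@H]1[C@]1(C(O)/C=C/C(C)(C)O)CO1 | intermediate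
22 | (1S,3S,4R,6S)-4-{(2R)-2-[(2E)-4-hydroxy-4-methylpent-2-enoyl]oxiran-2-yl}-1-methyl-2-oxo-7-oxabicyclo[4.1.0]heptan-3-yl 3-methylbutanoate | CC(C)CC(=O)O[C@@H]1C(=O)[C@@]2(C)O[C@H]2C[C@H]1[C@]1(C(=O)/C=C/C(C)(C)O)CO1 | target

**Count**

Total step count: 16.
Longest linear sequence: 15 steps (steps 1–13, 15 and 16); step 14 is a one-step side branch.

**Steps most likely to fail**

Step 7. The ene step may take hydrogen from the C3 methyl group instead of from C2, because the C1 acyloxy group lowers the reactivity of the neighbouring C–H bonds; oxygen would then end up on the methyl carbon.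

Step 6. The potassium enolate may transfer the neighbouring acyl group to carbon, or the minor C6 enolate may expel isovalerate, before sulfonylation is complete. The fallback takes the ester off before the enolate chemistry and puts it back afterwards. It sets out from cycloadduct 7. AlMe3 with MeNH(OMe)·HCl should give the N-methoxy-N-methylamide F1. Excess MeMgBr should form the methyl ketone and cleave the ester, leaving β-hydroxy ketone F2. TESCl/imidazole gives silyl ether F3. KN(SiMe3)2/PhNTf2 should then give the silyl enol triflate F4 without complication, since a silyloxy group is neither a leaving group nor an acyl donor here. AcOH/THF/H2O frees the hydroxy enol triflate F5. 3-Methylbutanoyl chloride with pyridine and DMAP returns enol triflate 10, where the route is rejoined; steps 4–6 are replaced.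

Step 3. The cycloaddition may be too slow for this donor-substituted dienophile, so that isoprene oligomerises on the Lewis acid or the enantioselectivity erodes at the temperature needed. The fallback forms the same two bonds under auxiliary control with a stronger Lewis acid. It sets out from propiolic acid 2. Commercial (R)-4-benzyl-1,3-oxazolidin-2-one is acylated as in step 1 to give the ynoyl imide F6. 3-Methylbutanoic acid 4 is added as in step 2 to give the (E)-enol ester F7. Et2AlCl (1.4 equiv) and isoprene 6 in CH2Cl2 at −78 °C should give the auxiliary-bearing cycloadduct F8, the benzyl group covering the Si face of the chelated s-cis dienophile. Lithium ethanethiolate then gives thioester 8, where the route is rejoined, and releases the auxiliary for reuse.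

**Further compounds**

F1 | step 6 | (1R,6R)-6-[methoxy(methyl)carbamoyl]-3-methylcyclohex-3-en-1-yl 3-methylbutanoate | CC(C)CC(=O)O[C@@H]1CC(C)=CC[C@H]1C(=O)N(C)OC
F2 | step 6 | 1-[(1R,6R)-6-hydroxy-4-methylcyclohex-3-en-1-yl]ethan-1-one | O[C@@H]1CC(C)=CC[C@H]1C(C)=O
F3 | step 6 | 1-[(1R,6R)-4-methyl-6-(triethylsilyloxy)cyclohex-3-en-1-yl]ethan-1-one | CC[Si](CC)(CC)O[C@@H]1CC(C)=CC[C@H]1C(C)=O
F4 | step 6 | 1-[(1R,6R)-4-methyl-6-(triethylsilyloxy)cyclohex-3-en-1-yl]ethenyl trifluoromethanesulfonate | CC[Si](CC)(CC)O[C@@H]1CC(C)=CC[C@H]1C(=C)OS(=O)(=O)C(F)(F)F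
F5 | step 6 | 1-[(1R,6R)-6-hydroxy-4-methylcyclohex-3-en-1-yl]ethenyl trifluoromethanesulfonate | O[C@@H]1CC(C)=CC[C@H]1C(=C)OS(=O)(=O)C(F)(F)F
F6 | step 3 | (4R)-4-benzyl-3-(prop-2-ynoyl)-1,3-oxazolidin-2-one | C#CC(=O)N1[C@H](Cc2ccccc2)COC1=O
F7 | step 3 | (4R)-4-benzyl-3-[(2E)-3-(3-methylbutanoyloxy)prop-2-enoyl]-1,3-oxazolidin-2-one | CC(C)CC(=O)O/C=C/C(=O)N1[C@H](Cc2ccccc2)COC1=O
F8 | step 3 | (1R,6R)-6-[(4R)-4-benzyl-2-oxo-1,3-oxazolidine-3-carbonyl]-3-methylcyclohex-3-en-1-yl 3-methylbutanoate | CC(C)CC(=O)O[C@@H]1CC(C)=CC[C@H]1C(=O)N1[C@H](Cc2ccccc2)COC1=O
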